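## Retrosynthetic overview

1. Last step (C–O bond): the C4–O ester bond is made by SN2 opening of a macrocyclic trans-4,5-epoxide with 3-methylbut-2-enoic acid, with inversion at C4 and release of the C5–OH.
2. The 11-membered carbocycle (the only carbocycle) is closed just before that by ring-closing metathesis at C2=C3 of an acyclic epoxy trienone.
3. C8–C9: a (Z)-2-lithioallyl alkoxide (fragment A) is acylated by a (Z)-epoxy-enoyl Weinreb amide (fragment B).
4. Fragment A: geraniol → copper-catalysed SN2' propargylation (sets C1) → hydroxymethylation → trans-hydrostannation (sets C9=C10).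
5. Fragment B: acrolein → Wittig, reduction → Sharpless epoxidation (sets C4/C5) → oxidation → Z-selective Horner–Wadsworth–Emmons (C6=C7). Ring order: oxirane (step 7), carbocycle (step 11), oxirane opened (step 12).

Assumption and convention: ring atoms are numbered C1 (quaternary carbon with CH3 and 4-methylpent-3-enyl), C2=C3, C4 (O-acyl), C5 (CH3, OH), C6=C7, C8 (C=O), C9 (CH2OH)=C10, C11. In this numbering the target is 1S,4R,5S,2Z,6Z,9Z and is treated as the open hydroxy-enone tautomer.

## Route

Step 1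
Reactants: 1 geraniol
Product: 2 geranyl diethyl phosphate
Conditions: (EtO)2P(O)Cl, Et3N, DMAP (cat.), CH2Cl2, 0 °C → rt
Reagents that add atoms: diethyl chlorophosphate, CCOP(=O)(Cl)OCC
Why: O-phosphorylation of the primary allylic alcohol installs the leaving group for copper-catalysed allylic substitution; no stereocentre is formed.

Step 2
Reactants: 2 geranyl diethyl phosphate; 3 4,4,5,5-tetramethyl-2-[3-(trimethylsilyl)prop-2-yn-1-yl]-1,3,2-dioxaborolane
Product: 4 [(4S)-4-ethenyl-4,8-dimethylnon-7-en-1-yn-1-yl]trimethylsilane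
Conditions: CuCl (5 mol %), chiral sulfonate-bearing imidazolinium salt (NHC precursor, antipode giving 4S), NaOMe (1.5 equiv), THF, 22 °C
Reagents that add atoms: none
Why: NHC–copper-catalysed enantioselective allylic substitution, in which boron-to-copper transmetalation gives a monovalent copper allenyl species that attacks the γ-carbon (SN2') with propargyl selectivity, the chiral carbene choosing the alkene face and setting the quaternary C1 as S.

Step 3
Reactants: 4 silyl enyne
Product: 6 (5S)-5-ethenyl-5,9-dimethyldec-8-en-2-yn-1-ol, via lithium acetylide 5 (not isolated)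
Conditions: MeLi·LiBr, THF, 0 °C → rt; then (CH2O)n, −78 °C → rt; aq. NH4Cl
Reagents that add atoms: formaldehyde (as paraformaldehyde), C=O
Why: Desilylative lithiation of the alkynylsilane followed by acetylide 1,2-addition to formaldehyde gives the propargylic alcohol; C1 is untouched.

Step 4
Reactants: 6 propargylic alcohol
Product: 7 (2Z,5S)-5-ethenyl-5,9-dimethyl-2-(tributylstannyl)deca-2,8-dien-1-ol
Conditions: [Cp*RuCl]4 (2 mol %), Bu3SnH (1.1 equiv), CH2Cl2, rt
Reagents that add atoms: tributyltin hydride, CCCC[SnH](CCCC)CCCC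
Why: Hydroxyl-directed ruthenium-catalysed trans-hydrostannation places tin on the alkyne carbon next to the carbinol and hydrogen anti to it, so tin ends cis to the C11 methylene (the later C9=C10 Z geometry); the alkenes do not react.

Step 5
Reactants: 8 acrolein; 9 ethyl 2-(triphenyl-λ5-phosphanylidene)propanoate
Product: 10 ethyl (2E)-2-methylpenta-2,4-dienoate
Conditions: CH2Cl2, 0 °C → rt
Reagents that add atoms: none
Why: Wittig olefination with a stabilised ylide gives the E-trisubstituted alkene.

Step 6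
Reactants: 10 dienoate
Product: 11 (2E)-2-methylpenta-2,4-dien-1-ol
Conditions: i-Bu2AlH (2.2 equiv), CH2Cl2, −78 °C; aq. potassium sodium tartrate
Reagents that add atoms: none
Why: Hydride 1,2-reduction of the conjugated ester to the allylic alcohol leaves the alkene geometry intact.

Step 7
Reactants: 11 dienol
Product: 12 [(2S,3S)-3-ethenyl-2-methyloxiran-2-yl]methanol
Conditions: Ti(OiPr)4 (10 mol %), L-(+)-diethyl tartrate (12 mol %), t-BuOOH (2 equiv), 4 Å MS, CH2Cl2, −20 °C
Reagents that add atoms: tert-butyl hydroperoxide, CC(C)(C)OO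
Why: Sharpless asymmetric epoxidation, in which the allylic hydroxyl binds the titanium tartrate so only the 2,3-alkene reacts and L-(+)-tartrate delivers oxygen to the face giving the 2S,3S trans-epoxide (C5 S, C4 S).

Step 8
Reactants: 12 epoxy alcohol
Product: 13 (2R,3S)-3-ethenyl-2-methyloxirane-2-carbaldehyde
Conditions: TEMPO (10 mol %), PhI(OAc)2 (1.1 equiv), CH2Cl2, 0 °C → rt; used crude
Reagents that add atoms: none
Why: Oxoammonium (TEMPO) oxidation of the primary alcohol; the aldehyde α-carbon is quaternary, so it cannot epimerise (the descriptor changes only through CIP priorities).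

Step 9
Reactants: 13 epoxy aldehyde
Product: 14 (2Z)-3-[(2S,3S)-3-ethenyl-2-methyloxiran-2-yl]-N-methoxy-N-methylprop-2-enamide
Conditions: (CF3CH2O)2P(O)CH2C(O)N(OMe)Me, KN(SiMe3)2, 18-crown-6, THF, −78 °C
Reagents that add atoms: bis(2,2,2-trifluoroethyl) [2-(methoxy(methyl)amino)-2-oxoethyl]phosphonate, CON(C)C(=O)CP(=O)(OCC(F)(F)F)OCC(F)(F)F
Why: Still–Gennari-type Horner–Wadsworth–Emmons olefination, in which the electron-poor phosphonate with a dissociated potassium ion eliminates from the kinetic adduct and gives the Z-enamide (C6=C7).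

Step 10
Reactants: 7 vinylstannane; 14 Weinreb amide
Product: 16 (1Z,4Z,7S)-7-ethenyl-1-[(2S,3S)-3-ethenyl-2-methyloxiran-2-yl]-4-(hydroxymethyl)-7,11-dimethyldodeca-1,4,10-trien-3-one, via dilithio alkoxide 15 (not isolated)
Conditions: 7 (1.2 equiv), MeLi (1.0 equiv per 7) then n-BuLi (1.1 equiv), THF, −78 → −40 °C; 14, −78 °C; aq. NH4Cl, cold
Reagents that add atoms: none
Why: Tin–lithium exchange keeps the alkene geometry and the vinyllithium adds once to the Weinreb amide (stable chelate), so the C8 ketone appears only on work-up, while the epoxide is inert to the organolithium at −78 °C.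

Step 11
Reactants: 16 acyclic epoxy trienone
Product: 17 (1S,2Z,5Z,8S,9Z,11S)-5-(hydroxymethyl)-1,8-dimethyl-8-(4-methylpent-3-en-1-yl)-12-oxabicyclo[9.1.0]dodeca-2,5,9-trien-4-one
Conditions: second-generation Hoveyda–Grubbs catalyst RuCl2(H2IMes)(=CH–C6H4-2-OiPr) (10–15 mol %), 1,4-benzoquinone (cat.), toluene (1 mM), 60–80 °C, Ar sparge
Reagents that add atoms: none
Why: Ring-closing metathesis, in which ruthenium loads on the unhindered vinyl oxirane terminus and closes onto the neopentyl vinyl group of a chain pre-folded by two cis alkenes; the 11-membered ring should admit only a cis (Z) C2=C3.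

Step 12
Reactants: 17 macrocyclic epoxide; 18 3-methylbut-2-enoic acid (senecioic acid)
Product: 19 target, (1R,2Z,4S,6Z,9Z,11S)-11-hydroxy-7-(hydroxymethyl)-4,11-dimethyl-4-(4-methylpent-3-en-1-yl)-8-oxocycloundeca-2,6,9-trien-1-yl 3-methylbut-2-enoate
Conditions: (salen)Co [salen = N,N'-bis(3,5-di-tert-butylsalicylidene)-trans-1,2-cyclohexanediamine dianion] (10 mol %, the antipode matched to 17), air, 18 (1.5 equiv), i-Pr2NEt (1.0 equiv), 4 Å MS, t-BuOMe, 0 °C → rt; the mismatched complex is the control
Reagents that add atoms: none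
Why: Proposed new method: the trivalent cobalt carboxylate (salen)Co(O2CCH=CMe2), formed in situ from the divalent complex, air and 18, acts twice (one cobalt as Lewis acid on the epoxide oxygen, a second as carboxylate carrier) and delivers the acid by SN2 to C4 with inversion (S → R) while C5 keeps its oxygen (S). C4 is favoured because it is secondary and allylic, whereas C5 is tertiary and flanked by the electron-poor enone, SN2' at C2 is blocked by the quaternary C1, and attack at C7 would be α to the ketone. The closest known reactions are the cobalt–salen-catalysed addition of carboxylic acids to meso and terminal epoxides and the Ti(OiPr)4-mediated C3 opening of 2,3-epoxy alcohols by carboxylic acids; new here are a trisubstituted bis-allylic epoxide in a medium ring, an α,β-unsaturated acid and no directing hydroxyl.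

## Compound list

1 | geraniol, (2E)-3,7-dimethylocta-2,6-dien-1-ol | CC(C)=CCC/C(C)=C/CO | starting material
2 | geranyl diethyl phosphate | CC(C)=CCC/C(C)=C/COP(=O)(OCC)OCC | intermediate
3 | 4,4,5,5-tetramethyl-2-[3-(trimethylsilyl)prop-2-yn-1-yl]-1,3,2-dioxaborolane | C[Si](C)(C)C#CCB1OC(C)(C)C(C)(C)O1 | starting material
4 | [(4S)-4-ethenyl-4,8-dimethylnon-7-en-1-yn-1-yl]trimethylsilane | CC(C)=CCC[C@](C)(C=C)CC#C[Si](C)(C)C | intermediate
5 | lithium acetylide, [(4S)-4-ethenyl-4,8-dimethylnon-7-en-1-yn-1-yl]lithium (not isolated) | CC(C)=CCC[C@](C)(C=C)CC#C[Li] | intermediate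
6 | (5S)-5-ethenyl-5,9-dimethyldec-8-en-2-yn-1-ol | CC(C)=CCC[C@](C)(C=C)CC#CCO | intermediate
7 | (2Z,5S)-5-ethenyl-5,9-dimethyl-2-(tributylstannyl)deca-2,8-dien-1-ol | CC(C)=CCC[C@](C)(C=C)C/C=C(CO)\[Sn](CCCC)(CCCC)CCCC | intermediate
8 | acrolein, prop-2-enal | C=CC=O | starting material
9 | ethyl 2-(triphenyl-λ5-phosphanylidene)propanoate | CCOC(=O)C(C)=P(c1ccccc1)(c1ccccc1)c1ccccc1 | starting material
10 | ethyl (2E)-2-methylpenta-2,4-dienoate | C=C/C=C(\C)C(=O)OCC | intermediate
11 | (2E)-2-methylpenta-2,4-dien-1-ol | C=C/C=C(\C)CO | intermediate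
12 | [(2S,3S)-3-ethenyl-2-methyloxiran-2-yl]methanol | C=C[C@@H]1O[C@@]1(C)CO | intermediate
13 | (2R,3S)-3-ethenyl-2-methyloxirane-2-carbaldehyde | C=C[C@@H]1O[C@@]1(C)C=O | intermediate
14 | (2Z)-3-[(2S,3S)-3-ethenyl-2-methyloxiran-2-yl]-N-methoxy-N-methylprop-2-enamide | C=C[C@@H]1O[C@@]1(C)/C=C\C(=O)N(C)OC | intermediate
15 | dilithio alkoxide, lithium (2E,5S)-5-ethenyl-2-lithio-5,9-dimethyldeca-2,8-dien-1-olate (not isolated) | CC(C)=CCC[C@](C)(C=C)C/C=C(CO[Li])\[Li] | intermediate
16 | (1Z,4Z,7S)-7-ethenyl-1-[(2S,3S)-3-ethenyl-2-methyloxiran-2-yl]-4-(hydroxymethyl)-7,11-dimethyldodeca-1,4,10-trien-3-one | CC(C)=CCC[C@](C)(C=C)C/C=C(CO)\C(=O)/C=C\[C@]1(C)O[C@H]1C=C | intermediate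
17 | (1S,2Z,5Z,8S,9Z,11S)-5-(hydroxymethyl)-1,8-dimethyl-8-(4-methylpent-3-en-1-yl)-12-oxabicyclo[9.1.0]dodeca-2,5,9-trien-4-one (C1 S, trans-4S,5S-epoxide) | CC(C)=CCC[C@]1(C)/C=C\[C@@H]2O[C@@]2(C)/C=C\C(=O)/C(CO)=C\C1 | intermediate
18 | 3-methylbut-2-enoic acid (senecioic acid) | CC(C)=CC(=O)O | starting material
19 | (1R,2Z,4S,6Z,9Z,11S)-11-hydroxy-7-(hydroxymethyl)-4,11-dimethyl-4-(4-methylpent-3-en-1-yl)-8-oxocycloundeca-2,6,9-trien-1-yl 3-methylbut-2-enoate | CC(C)=CCC[C@]1(C)/C=C\[C@@H](OC(=O)C=C(C)C)[C@@](C)(O)/C=C\C(=O)/C(CO)=C\C1 | target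

## Step count and risks

Total step count: 12. Longest linear sequence: 8 steps (steps 5–12, from acrolein); the geraniol branch is 4 steps before the union. No protecting groups are used.

The three steps most likely to fail:

Step 12 (the proposed new acyloxylation). The risk is no turnover on a trisubstituted epoxide or wrong regiochemistry. The fallback uses known chemistry and sets out from 17. The primary alcohol of 17 is silylated (t-BuPh2SiCl, imidazole, CH2Cl2) to the silyl ether F1. Dilute acid (HClO4 cat., THF–H2O, 0 °C) then hydrates the epoxide by anti attack of water at the allylic C4 to give the 4R,5S-diol F2. The secondary C4 hydroxyl alone is acylated with 3-methylbut-2-enoic anhydride and DMAP in pyridine, the tertiary C5–OH staying free, to give the ester F3. HF·pyridine removes the silyl group and the route is rejoined at 19.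

Step 11 (ring-closing metathesis). The risks are the neopentyl vinyl group and the rigidity of the trans-epoxide in an 11-membered ring.

Step 10 (fragment union). The risks are incomplete tin–lithium exchange next to an alkoxide, attack on the vinyl epoxide, and Z → E drift of the enone. The fallback changes the organometallic and sets out from 7. Iodine (CH2Cl2, 0 °C) replaces tin with retention to give the vinyl iodide F4. MeMgCl (deprotonation) and then i-PrMgCl·LiCl (iodine–magnesium exchange, THF, −20 °C) give the milder alkenylmagnesium alkoxide F5, which adds to 14 and returns to 16.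

Further compounds

F1 | step 12 | (1S,2Z,5Z,8S,9Z,11S)-5-({[tert-butyl(diphenyl)silyl]oxy}methyl)-1,8-dimethyl-8-(4-methylpent-3-en-1-yl)-12-oxabicyclo[9.1.0]dodeca-2,5,9-trien-4-one | CC(C)=CCC[C@]1(C)/C=C\[C@@H]2O[C@@]2(C)/C=C\C(=O)/C(CO[Si](c2ccccc2)(c2ccccc2)C(C)(C)C)=C\C1
F2 | step 12 | (2Z,5S,6Z,8R,9S,10Z)-2-({[tert-butyl(diphenyl)silyl]oxy}methyl)-8,9-dihydroxy-5,9-dimethyl-5-(4-methylpent-3-en-1-yl)cycloundeca-2,6,10-trien-1-one | CC(C)=CCC[C@]1(C)/C=C\[C@@H](O)[C@@](C)(O)/C=C\C(=O)/C(CO[Si](c2ccccc2)(c2ccccc2)C(C)(C)C)=C\C1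
F3 | step 12 | (1R,2Z,4S,6Z,9Z,11S)-7-({[tert-butyl(diphenyl)silyl]oxy}methyl)-11-hydroxy-4,11-dimethyl-4-(4-methylpent-3-en-1-yl)-8-oxocycloundeca-2,6,9-trien-1-yl 3-methylbut-2-enoate | CC(C)=CCC[C@]1(C)/C=C\[C@@H](OC(=O)C=C(C)C)[C@@](C)(O)/C=C\C(=O)/C(CO[Si](c2ccccc2)(c2ccccc2)C(C)(C)C)=C\C1
F4 | step 10 | (2Z,5S)-5-ethenyl-2-iodo-5,9-dimethyldeca-2,8-dien-1-ol | CC(C)=CCC[C@](C)(C=C)C/C=C(CO)\I
F5 | step 10 | chloromagnesium (2Z,5S)-2-(chloromagnesio)-5-ethenyl-5,9-dimethyldeca-2,8-dien-1-olate (not isolated) | CC(C)=CCC[C@](C)(C=C)C/C=C(CO[Mg]Cl)\[Mg]Cl
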